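Ring A holds O1 and the C4 hydroxyl on the two carbons that flank C3a, so O1–C7a=C3a–C4(OH) is the enol ether of a 2-substituted cyclohexane-1,3-dione. Ring A is therefore carried as ethyl 3,5-dioxocyclohexanecarboxylate, whose carbon between the carbonyl groups becomes C3a. Its ring B arylidene derivative, unmasked from a sulfinate adduct, takes up a chiral ring C benzylsulfonium ylide at the future C3; the enolate so formed closes the dihydrofuran by O-alkylation at C2 with loss of the sulfide. One operation makes C2–C3 and O1–C2 and sets both stereocentres, and the two equivalent dione oxygens need no differentiation. Aromatisation, ester-to-aldehyde adjustment and MOM removal follow.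

Key step: step 6

Assumption: (1R,4R,5R)-isothiocineole is taken as a commercial sulfide (otherwise one step from (R)-limonene, sulfur and γ-terpinene), and the sense of induction of its benzyl ylide is taken from the facial model given in step 6; if the opposite sense were found, the enantiomeric sulfide would be used with no other change.

Step 1
Reactants: 1 3,5-dihydroxybenzaldehyde
Product: 2 3,5-bis(methoxymethoxy)benzaldehyde
Conditions: MOMCl (2.5 equiv), iPr2NEt (3 equiv), CH2Cl2, 0 °C to rt
Reagents that add atoms: chloromethyl methyl ether (MOMCl), COCCl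
Why: Williamson-type O-alkylation of both phenols gives the bis-MOM ether, which should survive every basic, hydride and oxidative step up to the final acid treatment.

Step 2
Reactants: 2 3,5-bis(methoxymethoxy)benzaldehyde, 3 ethyl 3,5-dioxocyclohexane-1-carboxylate
Product: 4 ethyl 4-{[3,5-bis(methoxymethoxy)phenyl](4-methylbenzenesulfonyl)methyl}-3-hydroxy-5-oxocyclohex-3-ene-1-carboxylate (enol form, racemic diastereomer mixture)
Conditions: 4-MeC6H4SO2Na (1.5 equiv), AcOH (2 equiv), EtOH–H2O (1:1), rt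
Reagents that add atoms: sodium p-toluenesulfinate, Cc1ccc(cc1)S(=O)[O-].[Na+]
Why: Knoevenagel condensation at the carbon between the two carbonyl groups, then conjugate addition of sulfinate (three-component sulfonylalkylation of a 1,3-dicarbonyl compound), should store the reactive arylidene dione as a stable adduct before a second dione can add.

Step 3
Reactants: 5 4-(methoxymethoxy)benzaldehyde
Product: 6 [4-(methoxymethoxy)phenyl]methanol
Conditions: NaBH4, MeOH, 0 °C
Reagents that add atoms: none
Why: Borohydride reduction of the aldehyde to the benzylic alcohol leaves the MOM acetal untouched.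

Step 4
Reactants: 6 [4-(methoxymethoxy)phenyl]methanol
Product: 7 1-(bromomethyl)-4-(methoxymethoxy)benzene
Conditions: CBr4, PPh3, CH2Cl2, 0 °C
Reagents that add atoms: carbon tetrabromide, BrC(Br)(Br)Br
Why: The Appel reaction converts the benzylic alcohol into the bromide under neutral conditions that spare the acid-labile MOM ether; the bromide is used without storage.

Step 5
Reactants: 7 1-(bromomethyl)-4-(methoxymethoxy)benzene, 8 (1R,4R,5R)-isothiocineole
Product: 9 (1R,4R,5R)-6-[4-(methoxymethoxy)benzyl]-4,7,7-trimethyl-6-thiabicyclo[3.2.1]octan-6-ium trifluoromethanesulfonate (benzyl group exo on sulfur)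
Conditions: LiOSO2CF3 (3 equiv), CH2Cl2–H2O, rt
Reagents that add atoms: lithium trifluoromethanesulfonate, [Li+].[O-]S(=O)(=O)C(F)(F)F
Why: SN2 S-alkylation of the sulfide on its exo lone pair (away from the three-carbon bridge) should give one sulfonium diastereomer, and exchange of bromide for triflate stops the reverse dealkylation.

Step 6
Reactants: 4 ethyl 4-{[3,5-bis(methoxymethoxy)phenyl](4-methylbenzenesulfonyl)methyl}-3-hydroxy-5-oxocyclohex-3-ene-1-carboxylate, 9 (1R,4R,5R)-6-[4-(methoxymethoxy)benzyl]-4,7,7-trimethyl-6-thiabicyclo[3.2.1]octan-6-ium trifluoromethanesulfonate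
Product: 13 ethyl (2S,3S)-3-[3,5-bis(methoxymethoxy)phenyl]-2-[4-(methoxymethoxy)phenyl]-4-oxo-2,3,4,5,6,7-hexahydro-1-benzofuran-6-carboxylate (both C6 epimers), via arylidene dione 10 (not isolated), via sulfonium ylide 11 (not isolated), via betaine 12 (not isolated)
Conditions: Cs2CO3 (3 equiv), 9 (1.3 equiv), CH2Cl2–MeCN, −20 °C to rt
Reagents that add atoms: none
Why: Cs2CO3 deprotonates the enol of 4 and triggers E1cB loss of sulfinate to the highly electrophilic 2-arylidene-1,3-dione 10, and it deprotonates 9 to the semi-stabilised ylide 11, which adds in Michael fashion to the exocyclic carbon (future C3) to give the sulfonium enolate betaine 12. An enolate oxygen then displaces isothiocineole from the benzylic carbon (future C2) in a 5-exo-tet O-alkylation with inversion, which forms the O1–C2 bond and closes the dihydrofuran ring. The closest known reaction type is the sulfur ylide Michael-initiated formal (4+1) annulation of 2-alkylidene-1,3-dicarbonyl compounds and o-quinone methides to trans-2,3-dihydrofurans, run here with an isothiocineole-derived chiral benzylsulfonium ylide. C2 is set by the sulfide, since the ylide should react in the conformer with its aryl group syn to the sulfur lone pair and on the face anti to the exo methyl of the CMe2 carbon, so that the following inversion delivers 2S; C3 is set relative to C2 by the anti-periplanar betaine that places the two aryl groups trans, which gives 3S, while C6 forms as both epimers and is erased in step 7. The step needs O- over C-alkylation of the enolate and conjugate over carbonyl addition of the ylide: the cyclic dione enolate closes through oxygen to an unstrained vinylogous ester (a spirocyclopropane, if formed, is a donor-acceptor cyclopropane that should ring-expand to the same trans product), and no aldehyde is present because the formyl carbon is carried as the ester. Either dione oxygen may close the ring, since both lead to the same constitution.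

Step 7
Reactants: 13 ethyl (2S,3S)-3-[3,5-bis(methoxymethoxy)phenyl]-2-[4-(methoxymethoxy)phenyl]-4-oxo-2,3,4,5,6,7-hexahydro-1-benzofuran-6-carboxylate
Product: 16 ethyl (2S,3S)-3-[3,5-bis(methoxymethoxy)phenyl]-4-hydroxy-2-[4-(methoxymethoxy)phenyl]-2,3-dihydro-1-benzofuran-6-carboxylate, via selenide 14 (not isolated), via dienone 15 (not isolated)
Conditions: LiN(iPr)2 (1.2 equiv), THF, −78 °C; PhSeBr, −78 °C; then H2O2 (30% aq.), pyridine, CH2Cl2, 0 °C to rt
Reagents that add atoms: none
Why: Kinetic enolate selenenylation and selenoxide syn-elimination (ketone dehydrogenation) should give a cyclohexadienone that tautomerises at once to the phenol of ring A; whichever α or γ site is selenenylated the same arene results, and C2–H and C3–H are not acidic, so both stereocentres survive.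

Step 8
Reactants: 16 ethyl (2S,3S)-3-[3,5-bis(methoxymethoxy)phenyl]-4-hydroxy-2-[4-(methoxymethoxy)phenyl]-2,3-dihydro-1-benzofuran-6-carboxylate
Product: 17 (2S,3S)-3-[3,5-bis(methoxymethoxy)phenyl]-6-(hydroxymethyl)-2-[4-(methoxymethoxy)phenyl]-2,3-dihydro-1-benzofuran-4-ol
Conditions: (iBu)2AlH (4 equiv), CH2Cl2, −78 to 0 °C; aq. potassium sodium tartrate work-up
Reagents that add atoms: none
Why: Hydride reduction of the aryl ester gives the benzylic alcohol, with the phenol carried as its aluminium phenoxide and the MOM ethers and the dihydrofuran inert at low temperature.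

Step 9
Reactants: 17 (2S,3S)-3-[3,5-bis(methoxymethoxy)phenyl]-6-(hydroxymethyl)-2-[4-(methoxymethoxy)phenyl]-2,3-dihydro-1-benzofuran-4-ol
Product: 18 (2S,3S)-3-[3,5-bis(methoxymethoxy)phenyl]-4-hydroxy-2-[4-(methoxymethoxy)phenyl]-2,3-dihydro-1-benzofuran-6-carbaldehyde
Conditions: activated MnO2 (15 equiv), EtOAc, rt
Reagents that add atoms: none
Why: MnO2 oxidation is selective for the benzylic alcohol and should stop at the aldehyde while leaving the single free phenol (meta to the carbinol) and the benzylic ether C2–H alone.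

Step 10
Reactants: 18 (2S,3S)-3-[3,5-bis(methoxymethoxy)phenyl]-4-hydroxy-2-[4-(methoxymethoxy)phenyl]-2,3-dihydro-1-benzofuran-6-carbaldehyde
Product: 19 (2S,3S)-3-(3,5-dihydroxyphenyl)-4-hydroxy-2-(4-hydroxyphenyl)-2,3-dihydro-1-benzofuran-6-carbaldehyde
Conditions: 2 M HCl, MeOH–THF–H2O, 40 °C
Reagents that add atoms: none
Why: Acid-catalysed acetal hydrolysis removes the three MOM groups; C3 cannot epimerise, and any reversible ionisation at C2 should reclose to the favoured trans ring, so the configuration is kept.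

Compound list
1 | 3,5-dihydroxybenzaldehyde | O=Cc1cc(O)cc(O)c1 | starting material
2 | 3,5-bis(methoxymethoxy)benzaldehyde | O=Cc1cc(OCOC)cc(OCOC)c1 | intermediate
3 | ethyl 3,5-dioxocyclohexane-1-carboxylate | CCOC(=O)C1CC(=O)CC(=O)C1 | starting material
4 | ethyl 4-{[3,5-bis(methoxymethoxy)phenyl](4-methylbenzenesulfonyl)methyl}-3-hydroxy-5-oxocyclohex-3-ene-1-carboxylate | CCOC(=O)C1CC(O)=C(C(c2cc(OCOC)cc(OCOC)c2)S(=O)(=O)c2ccc(C)cc2)C(=O)C1 | intermediate
5 | 4-(methoxymethoxy)benzaldehyde | O=Cc1ccc(OCOC)cc1 | starting material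
6 | [4-(methoxymethoxy)phenyl]methanol | OCc1ccc(OCOC)cc1 | intermediate
7 | 1-(bromomethyl)-4-(methoxymethoxy)benzene | BrCc1ccc(OCOC)cc1 | intermediate
8 | (1R,4R,5R)-4,7,7-trimethyl-6-thiabicyclo[3.2.1]octane (isothiocineole) | C[C@@H]1CC[C@@H]2C[C@H]1SC2(C)C | starting material
9 | (1R,4R,5R)-6-[4-(methoxymethoxy)benzyl]-4,7,7-trimethyl-6-thiabicyclo[3.2.1]octan-6-ium trifluoromethanesulfonate | C[C@@H]1CC[C@@H]2C[C@H]1[S@@+](Cc3ccc(OCOC)cc3)C2(C)C.[O-]S(=O)(=O)C(F)(F)F | intermediate
10 | ethyl 4-{[3,5-bis(methoxymethoxy)phenyl]methylidene}-3,5-dioxocyclohexane-1-carboxylate | CCOC(=O)C1CC(=O)C(=Cc2cc(OCOC)cc(OCOC)c2)C(=O)C1 | intermediate (not isolated)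
11 | [4-(methoxymethoxy)phenyl][(1R,4R,5R)-4,7,7-trimethyl-6-thiabicyclo[3.2.1]octan-6-ium-6-yl]methanide (ylide of 9) | C[C@@H]1CC[C@@H]2C[C@H]1[S@@+]([CH-]c3ccc(OCOC)cc3)C2(C)C | intermediate (not isolated)
12 | 2-{(1S,2R)-1-[3,5-bis(methoxymethoxy)phenyl]-2-[4-(methoxymethoxy)phenyl]-2-[(1R,4R,5R)-4,7,7-trimethyl-6-thiabicyclo[3.2.1]octan-6-ium-6-yl]ethyl}-5-(ethoxycarbonyl)-3-oxocyclohex-1-en-1-olate (betaine) | C[C@@H]1CC[C@@H]2C[C@H]1[S@@+]([C@@H](c3ccc(OCOC)cc3)[C@@H](c3cc(OCOC)cc(OCOC)c3)C3=C([O-])CC(CC3=O)C(=O)OCC)C2(C)C | intermediate (not isolated)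
13 | ethyl (2S,3S)-3-[3,5-bis(methoxymethoxy)phenyl]-2-[4-(methoxymethoxy)phenyl]-4-oxo-2,3,4,5,6,7-hexahydro-1-benzofuran-6-carboxylate (both C6 epimers) | CCOC(=O)C1CC(=O)C2=C(C1)O[C@H](c1ccc(OCOC)cc1)[C@H]2c1cc(OCOC)cc(OCOC)c1 | intermediate
14 | ethyl (2S,3S)-3-[3,5-bis(methoxymethoxy)phenyl]-2-[4-(methoxymethoxy)phenyl]-4-oxo-5-(phenylselanyl)-2,3,4,5,6,7-hexahydro-1-benzofuran-6-carboxylate | CCOC(=O)C1C([Se]c3ccccc3)C(=O)C2=C(C1)O[C@H](c1ccc(OCOC)cc1)[C@H]2c1cc(OCOC)cc(OCOC)c1 | intermediate (not isolated)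
15 | ethyl (2S,3S)-3-[3,5-bis(methoxymethoxy)phenyl]-2-[4-(methoxymethoxy)phenyl]-4-oxo-2,3,4,7-tetrahydro-1-benzofuran-6-carboxylate | CCOC(=O)C1=CC(=O)C2=C(C1)O[C@H](c1ccc(OCOC)cc1)[C@H]2c1cc(OCOC)cc(OCOC)c1 | intermediate (not isolated)
16 | ethyl (2S,3S)-3-[3,5-bis(methoxymethoxy)phenyl]-4-hydroxy-2-[4-(methoxymethoxy)phenyl]-2,3-dihydro-1-benzofuran-6-carboxylate | CCOC(=O)c1cc(O)c2c(c1)O[C@H](c1ccc(OCOC)cc1)[C@H]2c1cc(OCOC)cc(OCOC)c1 | intermediate
17 | (2S,3S)-3-[3,5-bis(methoxymethoxy)phenyl]-6-(hydroxymethyl)-2-[4-(methoxymethoxy)phenyl]-2,3-dihydro-1-benzofuran-4-ol | OCc1cc(O)c2c(c1)O[C@H](c1ccc(OCOC)cc1)[C@H]2c1cc(OCOC)cc(OCOC)c1 | intermediate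
18 | (2S,3S)-3-[3,5-bis(methoxymethoxy)phenyl]-4-hydroxy-2-[4-(methoxymethoxy)phenyl]-2,3-dihydro-1-benzofuran-6-carbaldehyde | O=Cc1cc(O)c2c(c1)O[C@H](c1ccc(OCOC)cc1)[C@H]2c1cc(OCOC)cc(OCOC)c1 | intermediate
19 | (2S,3S)-3-(3,5-dihydroxyphenyl)-4-hydroxy-2-(4-hydroxyphenyl)-2,3-dihydro-1-benzofuran-6-carbaldehyde | O=Cc1cc(O)c2c(c1)O[C@H](c1ccc(O)cc1)[C@H]2c1cc(O)cc(O)c1 | target

Total step count: 10. Longest linear sequence: 8 steps (steps 3, 4, 5, 6, 7, 8, 9, 10, from compound 5).

Steps most likely to fail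

Step 6. The ylide may select its face imperfectly, or the electron-rich benzylic sulfonium of the betaine may ionise before ring closure, and either would erode enantiomeric purity. Part of 9 may also be consumed by alkylating sulfinate or enolate. The fallback sets out from 7 and 4 and comes back at 16; it replaces reagent control by a racemic annulation and a resolution. Compound 7 and tetrahydrothiophene (acetone, rt) should give 1-[4-(methoxymethoxy)benzyl]thiolan-1-ium bromide F1. F1 and 4 with Cs2CO3 in CH2Cl2–MeCN should give the racemic trans annulation product, ethyl rac-(2S,3S)-3-[3,5-bis(methoxymethoxy)phenyl]-2-[4-(methoxymethoxy)phenyl]-4-oxo-2,3,4,5,6,7-hexahydro-1-benzofuran-6-carboxylate F2. The conditions of step 7 should turn F2 into the racemic phenol, ethyl rac-(2S,3S)-3-[3,5-bis(methoxymethoxy)phenyl]-4-hydroxy-2-[4-(methoxymethoxy)phenyl]-2,3-dihydro-1-benzofuran-6-carboxylate F3. Preparative chromatography of F3 on a chiral stationary phase would then separate the enantiomers, the (2S,3S) enantiomer being 16.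

Step 2. The arylidene dione may be intercepted by a second molecule of dione (bis-adduct formation) faster than by sulfinate. The fallback sets out from 2 and 3 and comes back at 4; it traps the Knoevenagel product with a thiol and raises the sulfur oxidation level afterwards. Compounds 2 and 3 with 4-methylbenzenethiol (L-proline cat., EtOH, rt; three-component thia-Michael trapping) should give ethyl 4-{[3,5-bis(methoxymethoxy)phenyl][(4-methylphenyl)sulfanyl]methyl}-3-hydroxy-5-oxocyclohex-3-ene-1-carboxylate F4. Oxidation of F4 with mCPBA (2.1 equiv, CH2Cl2, 0 °C) should give sulfone 4.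

Step 7. The selenoxide may fail to find a syn hydrogen in one diastereomer, so that elimination stalls, or the selenium oxidant may over-oxidise the newly formed phenol. The fallback sets out from 13 and comes back at 16; it uses a Saegusa–Ito dehydrogenation instead. Compound 13 with LiN(iPr)2 and Me3SiCl (THF, −78 °C) should give the silyl dienol ether, ethyl (2S,3S)-3-[3,5-bis(methoxymethoxy)phenyl]-2-[4-(methoxymethoxy)phenyl]-4-[(trimethylsilyl)oxy]-2,3,6,7-tetrahydro-1-benzofuran-6-carboxylate F5. Treatment of F5 with Pd(OAc)2 (1.1 equiv, MeCN, rt) should give dienone 15, which tautomerises to 16.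

Further compounds
F1 | step 6 | 1-[4-(methoxymethoxy)benzyl]thiolan-1-ium bromide | C1CC[S+](C1)Cc1ccc(OCOC)cc1.[Br-]
F2 | step 6 | ethyl rac-(2S,3S)-3-[3,5-bis(methoxymethoxy)phenyl]-2-[4-(methoxymethoxy)phenyl]-4-oxo-2,3,4,5,6,7-hexahydro-1-benzofuran-6-carboxylate (racemate, both enantiomers written) | CCOC(=O)C1CC(=O)C2=C(C1)O[C@H](c1ccc(OCOC)cc1)[C@H]2c1cc(OCOC)cc(OCOC)c1.CCOC(=O)C1CC(=O)C2=C(C1)O[C@@H](c1ccc(OCOC)cc1)[C@@H]2c1cc(OCOC)cc(OCOC)c1
F3 | step 6 | ethyl rac-(2S,3S)-3-[3,5-bis(methoxymethoxy)phenyl]-4-hydroxy-2-[4-(methoxymethoxy)phenyl]-2,3-dihydro-1-benzofuran-6-carboxylate (racemate, both enantiomers written) | CCOC(=O)c1cc(O)c2c(c1)O[C@H](c1ccc(OCOC)cc1)[C@H]2c1cc(OCOC)cc(OCOC)c1.CCOC(=O)c1cc(O)c2c(c1)O[C@@H](c1ccc(OCOC)cc1)[C@@H]2c1cc(OCOC)cc(OCOC)c1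
F4 | step 2 | ethyl 4-{[3,5-bis(methoxymethoxy)phenyl][(4-methylphenyl)sulfanyl]methyl}-3-hydroxy-5-oxocyclohex-3-ene-1-carboxylate | CCOC(=O)C1CC(O)=C(C(Sc2ccc(C)cc2)c2cc(OCOC)cc(OCOC)c2)C(=O)C1
F5 | step 7 | ethyl (2S,3S)-3-[3,5-bis(methoxymethoxy)phenyl]-2-[4-(methoxymethoxy)phenyl]-4-[(trimethylsilyl)oxy]-2,3,6,7-tetrahydro-1-benzofuran-6-carboxylate | CCOC(=O)C1C=C(O[Si](C)(C)C)C2=C(C1)O[C@H](c1ccc(OCOC)cc1)[C@H]2c1cc(OCOC)cc(OCOC)c1
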